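The target is disconnected at C8=C9 (ring-closing metathesis) and C6–C7 (methallyl addition), which leaves ring A (cyclopentane C1–C5), whose C5–C6 and C1–C10 bonds are made together. Numbering: C1 methyl-bearing fusion carbon, C4 isopropyl carbinol, C5 fusion CH, C6 ester carbon, C8 methyl-bearing alkene carbon. The key step exploits that O4, C6 and the methyl on C1 share one face of ring A while C10 lies on the other: a silylmethyl radical tethered to O4, generated from the (bromomethyl)dimethylsilyl ether of (R)-1-isopropyl-3-methylcyclopent-2-en-1-ol, carries C6 to C5, and the C1 radical so formed takes an allyl group from the opposite face, relaying the purchased C4 centre to C5 and C1.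

Key step: step 8

Remark: ring B is the seven-membered ring and the "top face" of ring A is the face that carries O4. The homoallyl unit is introduced as its iodide for a cleaner SN2 reaction, and the C6 epimers of 21 and 22 are carried together because step 13 removes that centre.

Step 1
Reactants: 1 (R)-2-hydroxy-3-methylbutanoic acid; 2 pivalaldehyde
Product: 3 (2R,5R)-2-tert-butyl-5-isopropyl-1,3-dioxolan-4-one (cis)
Conditions: TsOH (cat.), H2SO4 (cat.), pentane, reflux, Dean–Stark; crystallisation of the cis isomer
Reagents that add atoms: none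
Why: Acid-catalysed acetalization with removal of water (first stage of self-regeneration of stereocentres) leaves C5 untouched and sets the new acetal carbon cis to the isopropyl group, because the reversible reaction favours the isomer with both substituents on the same face, the minor trans isomer being removed by crystallisation.

Step 2
Reactants: 4 4-bromo-2-methylbut-1-ene
Product: 5 4-iodo-2-methylbut-1-ene
Conditions: NaI, acetone, reflux
Reagents that add atoms: sodium iodide, [Na+].[I-]
Why: Finkelstein halide exchange is driven by precipitation of NaBr from acetone and supplies a better SN2 partner for a hindered, thermally fragile enolate.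

Step 3
Reactants: 3 (2R,5R)-2-tert-butyl-5-isopropyl-1,3-dioxolan-4-one; 5 4-iodo-2-methylbut-1-ene
Product: 7 (2R,5R)-2-tert-butyl-5-isopropyl-5-(3-methylbut-3-en-1-yl)-1,3-dioxolan-4-one, via lithium enolate 6 (not isolated)
Conditions: LiN(iPr)2, THF, −78 °C; then 5, DMPU, −78 → −20 °C
Reagents that add atoms: none
Why: Enolate alkylation under self-regeneration of stereocentres: C5 becomes trigonal in 6 while the acetal carbon keeps the chiral information, the iodide approaches anti to the tert-butyl group and so takes the place of the former hydrogen (overall retention, 5R), and the iodide in DMPU should favour SN2 over E2.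

Step 4
Reactants: 7 (2R,5R)-2-tert-butyl-5-isopropyl-5-(3-methylbut-3-en-1-yl)-1,3-dioxolan-4-one
Product: 8 (2R,5R)-2-tert-butyl-5-isopropyl-5-(3-methylbut-3-en-1-yl)-1,3-dioxolan-4-ol (anomer mixture)
Conditions: iBu2AlH, CH2Cl2, −78 °C; aq. potassium sodium tartrate
Reagents that add atoms: none
Why: Partial reduction of the lactone-type carbonyl with iBu2AlH should stop at the aluminium hemiacetal at −78 °C because the congested tetrahedral intermediate does not collapse, giving the lactol (anomeric centre uncontrolled and irrelevant) without touching the alkene or the quaternary centre.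

Step 5
Reactants: 8 (2R,5R)-2-tert-butyl-5-isopropyl-5-(3-methylbut-3-en-1-yl)-1,3-dioxolan-4-ol
Product: 10 (3R)-6-methyl-3-(propan-2-yl)hepta-1,6-dien-3-ol, via hydroxy aldehyde 9 (not isolated)
Conditions: Ph3PCH3Br, KOtBu, THF, 0 °C; then 8, 0 °C → rt (excess ylide)
Reagents that add atoms: methyltriphenylphosphonium bromide, C[P+](c1ccccc1)(c1ccccc1)c1ccccc1.[Br-]
Why: Wittig methylenation of a lactol: deprotonation opens the ring, the hemiacetal alkoxide expels pivalaldehyde to leave the non-enolisable α-oxido aldehyde 9, which is methylenated, so the C4 stereocentre is carried through unchanged.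

Step 6
Reactants: 10 (3R)-6-methyl-3-(propan-2-yl)hepta-1,6-dien-3-ol
Product: 11 (1R)-3-methyl-1-(propan-2-yl)cyclopent-2-en-1-ol
Conditions: second-generation Grubbs catalyst (cat.), CH2Cl2, 40 °C; concentrated cold
Reagents that add atoms: none
Why: Ring-closing olefin metathesis of a 1,6-diene bearing a free tertiary allylic hydroxyl is fast and driven by loss of ethene, forming the trisubstituted cyclopentene without affecting the carbinol centre.

Step 7
Reactants: 11 (1R)-3-methyl-1-(propan-2-yl)cyclopent-2-en-1-ol; 12 (bromomethyl)chlorodimethylsilane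
Product: 13 (R)-(bromomethyl)dimethyl{[3-methyl-1-(propan-2-yl)cyclopent-2-en-1-yl]oxy}silane
Conditions: Et3N, DMAP (cat.), CH2Cl2, 0 °C → rt
Reagents that add atoms: none
Why: Silyl ether formation with a small, reactive chlorosilane under DMAP catalysis makes the O–Si bond at the tertiary oxygen under basic conditions that do not ionise the allylic C–O bond, so the configuration is retained.

Step 8
Reactants: 13 (R)-(bromomethyl)dimethyl{[3-methyl-1-(propan-2-yl)cyclopent-2-en-1-yl]oxy}silane; 14 allyltributylstannane
Product: 17 (3aR,4R,6aR)-6a-isopropyl-2,2,4-trimethyl-4-(prop-2-en-1-yl)hexahydro-2H-cyclopenta[d][1,2]oxasilole (cis-fused oxasilolane; allyl anti and methyl syn to the ring oxygen), via α-silyl radical 15 (not isolated), via tertiary C1 radical 16 (not isolated)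
Conditions: 14 (4 equiv), AIBN (portionwise), benzene, 80 °C
Reagents that add atoms: none
Why: Bu3Sn radical, released when AIBN-derived radicals add to 14, abstracts bromine from 13 to give α-silyl radical 15, which closes onto C5 of the ring alkene (new C5–C6 bond) to give tertiary radical 16; 16 adds to the terminal carbon of 14 and β-scission forms the C1–C10 bond and returns Bu3Sn radical to the chain. The closest known reaction types are the silicon-tethered radical cyclization of (bromomethyl)dimethylsilyl ethers of allylic alcohols and the Keck radical allylation used to end cyclization–trapping cascades. The one ring formed, the 1-oxa-2-silacyclopentane, closes 5-exo-trig and not 6-endo, because C5 carries only hydrogen whereas C1 is fully substituted and exo attack gives the more stable tertiary radical. C5 is controlled by the tether: a five-membered ring fused to a cyclopentane can only be cis, so C6 must bond on the face of O4. C1 is controlled by the new bicycle: the C6 methylene and the SiMe2 group cover the top face of the planar radical, so the stannane should approach from the other face, placing C10 anti and the methyl syn to O4. The step needs cyclization to outrun direct allylation of 15 and allylation to outrun decay of 16, which the absence of any tin hydride, a moderate excess of stannane and portionwise initiator are meant to secure.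

Step 9
Reactants: 17 (3aR,4R,6aR)-6a-isopropyl-2,2,4-trimethyl-4-(prop-2-en-1-yl)hexahydro-2H-cyclopenta[d][1,2]oxasilole
Product: 18 (1R,2S,3R)-2-(hydroxymethyl)-1-isopropyl-3-methyl-3-(prop-2-en-1-yl)cyclopentan-1-ol
Conditions: KF, KHCO3, 30% H2O2, THF/MeOH, rt
Reagents that add atoms: hydrogen peroxide, OO
Why: Tamao–Fleming oxidation: fluoride activates the alkoxysilane, hydroperoxide adds to silicon and C6 migrates from Si to O, turning C6–Si into C6–OH and freeing the C4 hydroxyl while the terminal alkene and all stereocentres stay untouched.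

Step 10
Reactants: 18 (1R,2S,3R)-2-(hydroxymethyl)-1-isopropyl-3-methyl-3-(prop-2-en-1-yl)cyclopentan-1-ol
Product: 19 (1R,2R,5R)-2-hydroxy-2-isopropyl-5-methyl-5-(prop-2-en-1-yl)cyclopentane-1-carbaldehyde
Conditions: TEMPO (cat.), PhI(OAc)2, CH2Cl2, rt; used crude
Reagents that add atoms: none
Why: TEMPO/PhI(OAc)2 oxidation (oxoammonium-mediated) selects the primary alcohol over the tertiary one, stops at the aldehyde and runs without base, so C5 next to the new carbonyl should not epimerise and retro-aldol cleavage is avoided (the descriptor at C5 changes only through CIP priorities).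

Step 11
Reactants: 19 (1R,2R,5R)-2-hydroxy-2-isopropyl-5-methyl-5-(prop-2-en-1-yl)cyclopentane-1-carbaldehyde; 20 3-bromo-2-methylprop-1-ene
Product: 21 (1R,2S,3R)-2-[(1RS)-1-hydroxy-3-methylbut-3-en-1-yl]-1-isopropyl-3-methyl-3-(prop-2-en-1-yl)cyclopentan-1-ol (C6 epimers)
Conditions: Zn dust, THF/sat. aq. NH4Cl, 0 °C → rt
Reagents that add atoms: none
Why: Barbier-type zinc-mediated allylation in aqueous medium adds the methallyl unit to the aldehyde (C6–C7 bond) under nearly neutral conditions that tolerate the free hydroxyl; the C6 carbinol forms as an epimer mixture, which is acceptable because step 13 erases that centre.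

Step 12
Reactants: 21 (1R,2S,3R)-2-[(1RS)-1-hydroxy-3-methylbut-3-en-1-yl]-1-isopropyl-3-methyl-3-(prop-2-en-1-yl)cyclopentan-1-ol
Product: 22 (3R,3aS,8aR)-3-isopropyl-6,8a-dimethyl-1,2,3,3a,4,5,8,8a-octahydroazulene-3,4-diol (C6 epimers; azulene C4)
Conditions: second-generation Grubbs catalyst (cat.), CH2Cl2 (high dilution), 40 °C
Reagents that add atoms: none
Why: Ring-closing olefin metathesis: the catalyst loads on the monosubstituted allyl group and closes onto the 1,1-disubstituted alkene, giving the trisubstituted C8=C9 alkene of the trans-fused ring B with loss of ethene and no change at the stereocentres.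

Step 13
Reactants: 22 (3R,3aS,8aR)-3-isopropyl-6,8a-dimethyl-1,2,3,3a,4,5,8,8a-octahydroazulene-3,4-diol
Product: 23 (3R,3aR,8aR)-3-hydroxy-3-isopropyl-6,8a-dimethyl-2,3,3a,5,8,8a-hexahydroazulen-4(1H)-one
Conditions: Dess–Martin periodinane, NaHCO3, CH2Cl2, 0 °C → rt
Reagents that add atoms: none
Why: Dess–Martin oxidation of the secondary alcohol (the tertiary one is inert) merges both C6 epimers into one ketone, and the bicarbonate buffer should keep the β,γ-alkene from moving into conjugation and the β-hydroxy ketone from dehydrating.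

Step 14
Reactants: 23 (3R,3aR,8aR)-3-hydroxy-3-isopropyl-6,8a-dimethyl-2,3,3a,5,8,8a-hexahydroazulen-4(1H)-one
Product: 24 (3R,3aS,4S,8aR)-3-isopropyl-6,8a-dimethyl-1,2,3,3a,4,5,8,8a-octahydroazulene-3,4-diol
Conditions: Me4NBH(OAc)3, MeCN/AcOH, −30 °C
Reagents that add atoms: none
Why: Evans–Saksena hydroxyl-directed reduction: the C4 hydroxyl exchanges onto boron and hydride is delivered intramolecularly to the face of the C6 carbonyl on which O4 and the C1 methyl lie, so H6 ends syn and the new hydroxyl anti to O4 (6S, the 1,3-anti diol), while the reagent does not reduce ketones without such delivery.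

Step 15
Reactants: 24 (3R,3aS,4S,8aR)-3-isopropyl-6,8a-dimethyl-1,2,3,3a,4,5,8,8a-octahydroazulene-3,4-diol; 25 2,2-dimethyl-4H-1,3-benzodioxin-4-one
Product: 27 (3R,3aS,4S,8aR)-3-hydroxy-3-isopropyl-6,8a-dimethyl-1,2,3,3a,4,5,8,8a-octahydroazulen-4-yl 2-hydroxybenzoate, via sodium alkoxide 26 (not isolated)
Conditions: NaN(SiMe3)2, THF, 0 °C; then 25, 0 °C → rt; aqueous work-up
Reagents that add atoms: none
Why: Alkoxide transacylation of a salicylic acid acetonide (benzodioxinone ring opening): the secondary C6 alkoxide adds to the lactone-type carbonyl, acetone is expelled and the phenoxide is released, so the salicylate arrives with its phenol free in one operation, with retention at C6 because only the O–acyl bond is made and with the hindered tertiary hydroxyl left alone.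

Compound list
1 | (R)-2-hydroxy-3-methylbutanoic acid | CC(C)[C@@H](O)C(O)=O | starting material
2 | pivalaldehyde (2,2-dimethylpropanal) | CC(C)(C)C=O | starting material
3 | (2R,5R)-2-tert-butyl-5-isopropyl-1,3-dioxolan-4-one (cis) | CC(C)[C@H]1O[C@@H](C(C)(C)C)OC1=O | intermediate
4 | 4-bromo-2-methylbut-1-ene | CC(=C)CCBr | starting material
5 | 4-iodo-2-methylbut-1-ene | CC(=C)CCI | intermediate
6 | lithium (2R)-2-tert-butyl-5-(propan-2-yl)-1,3-dioxol-4-olate (enolate of 3) | CC(C)C1=C([O-])O[C@H](C(C)(C)C)O1.[Li+] | intermediate
7 | (2R,5R)-2-tert-butyl-5-isopropyl-5-(3-methylbut-3-en-1-yl)-1,3-dioxolan-4-one | CC(C)[C@@]1(CCC(C)=C)O[C@@H](C(C)(C)C)OC1=O | intermediate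
8 | (2R,5R)-2-tert-butyl-5-isopropyl-5-(3-methylbut-3-en-1-yl)-1,3-dioxolan-4-ol (anomer mixture) | CC(C)[C@@]1(CCC(C)=C)O[C@@H](C(C)(C)C)OC1O | intermediate
9 | (2R)-2-hydroxy-5-methyl-2-(propan-2-yl)hex-5-enal | CC(C)[C@@](C=O)(CCC(C)=C)O | intermediate
10 | (3R)-6-methyl-3-(propan-2-yl)hepta-1,6-dien-3-ol | CC(C)[C@@](C=C)(CCC(C)=C)O | intermediate
11 | (1R)-3-methyl-1-(propan-2-yl)cyclopent-2-en-1-ol | CC1=C[C@](O)(C(C)C)CC1 | intermediate
12 | (bromomethyl)chlorodimethylsilane | C[Si](C)(Cl)CBr | starting material
13 | (R)-(bromomethyl)dimethyl{[3-methyl-1-(propan-2-yl)cyclopent-2-en-1-yl]oxy}silane | CC1=C[C@](O[Si](C)(C)CBr)(C(C)C)CC1 | intermediate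
14 | allyltributylstannane | C=CC[Sn](CCCC)(CCCC)CCCC | starting material
15 | α-silyl radical from 13 (bromine removed) | CC1=C[C@](O[Si](C)(C)[CH2])(C(C)C)CC1 | intermediate
16 | cyclised tertiary C1 radical (cis-fused oxasilolane) | C[C]1CC[C@]2(C(C)C)O[Si](C)(C)C[C@H]12 | intermediate
17 | (3aR,4R,6aR)-6a-isopropyl-2,2,4-trimethyl-4-(prop-2-en-1-yl)hexahydro-2H-cyclopenta[d][1,2]oxasilole | C=CC[C@@]1(C)CC[C@]2(C(C)C)O[Si](C)(C)C[C@H]12 | intermediate
18 | (1R,2S,3R)-2-(hydroxymethyl)-1-isopropyl-3-methyl-3-(prop-2-en-1-yl)cyclopentan-1-ol | C=CC[C@@]1(C)CC[C@@](O)(C(C)C)[C@@H]1CO | intermediate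
19 | (1R,2R,5R)-2-hydroxy-2-isopropyl-5-methyl-5-(prop-2-en-1-yl)cyclopentane-1-carbaldehyde | C=CC[C@@]1(C)CC[C@@](O)(C(C)C)[C@@H]1C=O | intermediate
20 | 3-bromo-2-methylprop-1-ene | CC(=C)CBr | starting material
21 | (1R,2S,3R)-2-[(1RS)-1-hydroxy-3-methylbut-3-en-1-yl]-1-isopropyl-3-methyl-3-(prop-2-en-1-yl)cyclopentan-1-ol | C=CC[C@@]1(C)CC[C@@](O)(C(C)C)[C@@H]1C(O)CC(C)=C | intermediate
22 | (3R,3aS,8aR)-3-isopropyl-6,8a-dimethyl-1,2,3,3a,4,5,8,8a-octahydroazulene-3,4-diol (C4 epimers, azulene numbering) | CC1=CC[C@@]2(C)CC[C@@](O)(C(C)C)[C@@H]2C(O)C1 | intermediate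
23 | (3R,3aR,8aR)-3-hydroxy-3-isopropyl-6,8a-dimethyl-2,3,3a,5,8,8a-hexahydroazulen-4(1H)-one | CC1=CC[C@@]2(C)CC[C@@](O)(C(C)C)[C@@H]2C(=O)C1 | intermediate
24 | (3R,3aS,4S,8aR)-3-isopropyl-6,8a-dimethyl-1,2,3,3a,4,5,8,8a-octahydroazulene-3,4-diol | CC1=CC[C@@]2(C)CC[C@@](O)(C(C)C)[C@@H]2[C@@H](O)C1 | intermediate
25 | 2,2-dimethyl-4H-1,3-benzodioxin-4-one | CC1(C)OC(=O)c2ccccc2O1 | starting material
26 | sodium C6 alkoxide of 24 | CC1=CC[C@@]2(C)CC[C@@](O)(C(C)C)[C@@H]2[C@@H]([O-])C1.[Na+] | intermediate
27 | (3R,3aS,4S,8aR)-3-hydroxy-3-isopropyl-6,8a-dimethyl-1,2,3,3a,4,5,8,8a-octahydroazulen-4-yl 2-hydroxybenzoate | CC1=CC[C@@]2(C)CC[C@@](O)(C(C)C)[C@@H]2[C@@H](OC(=O)c2ccccc2O)C1 | target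

Total step count: 15. Longest linear sequence: 14 steps (steps 1 and 3–15, from 1 to 27); step 2 is a one-step side branch.

Steps most likely to fail

1. Step 8. Capture of the hindered tertiary C1 radical by the stannane may be too slow, so that the chain dies and the radical is lost by disproportionation or hydrogen abstraction. Facial control may also erode, because the isopropyl group on C4 sits on the face that has to be attacked. Fallback for the slow capture, setting out from 13 and coming back at 18: the same tether-directed 5-exo closure is kept, but the cascade is ended by a Giese addition, which is much faster for a nucleophilic tertiary radical. Compound 13 is cyclised with Bu3SnH (slow addition) and AIBN in benzene at 80 °C in the presence of phenyl vinyl sulfone to give the 2-(phenylsulfonyl)ethyl oxasilolane F1. Deprotonation next to sulfur (LiN(iPr)2, THF, −78 °C) and alkylation with Me3SiCH2I should give the β-silyl sulfone F2. Fluoride-induced elimination of sulfinate and silyl fluoride (Bu4NF, THF, 65 °C) unveils the allyl group of 17, and oxidation of the C–Si bond in the same flask (KHCO3, 30% H2O2, MeOH) should deliver diol 18.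

2. Step 3. E2 loss of HI from the homoallylic iodide (to isoprene) and thermal decay of the hindered enolate may outpace C-alkylation. Fallback, setting out from 3 (through enolate 6) and coming back at 7: the enolate is alkylated with the allylic, far more reactive (E)-4-bromo-2-methylbut-2-en-1-yl acetate, again anti to the tert-butyl group, to give the allylic acetate F3. Formate hydrogenolysis under zerovalent palladium (Pd(OAc)2, PBu3, HCO2NH4, dioxane, 100 °C) then delivers hydride to the more substituted allyl terminus and should give the 1,1-disubstituted alkene of 7.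

3. Step 14. The hindered tertiary C4 hydroxyl may fail to exchange onto boron, leaving the ketone unreduced, or undirected hydride attack from the open face may give the wrong C6 configuration. Fallback, setting out from 23 and coming back at 27: external hydride is used on purpose (NaBH4, MeOH, −20 °C), so that it enters from the face opposite the C1 methyl and should give the C6-epimeric diol F4. Mitsunobu esterification with salicylic acid (PPh3, diisopropyl azodicarboxylate, toluene, 0 °C → rt) then inverts C6 and should give the target 27 directly, bypassing 24 and 26.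

Further compounds
F1 | step 8 | (3aR,4R,6aR)-6a-isopropyl-2,2,4-trimethyl-4-[2-(phenylsulfonyl)ethyl]hexahydro-2H-cyclopenta[d][1,2]oxasilole | O=S(=O)(CC[C@@]1(C)CC[C@]2(C(C)C)O[Si](C)(C)C[C@H]12)c1ccccc1
F2 | step 8 | (3aR,4R,6aR)-6a-isopropyl-2,2,4-trimethyl-4-[2-(phenylsulfonyl)-3-(trimethylsilyl)propyl]hexahydro-2H-cyclopenta[d][1,2]oxasilole (epimers at the sulfonyl carbon) | C[Si](C)(C)CC(C[C@@]1(C)CC[C@]2(C(C)C)O[Si](C)(C)C[C@H]12)S(=O)(=O)c1ccccc1
F3 | step 3 | (2E)-4-[(2R,4R)-2-tert-butyl-5-oxo-4-(propan-2-yl)-1,3-dioxolan-4-yl]-2-methylbut-2-en-1-yl acetate | CC(=O)OC/C(C)=C/C[C@]1(C(C)C)O[C@@H](C(C)(C)C)OC1=O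
F4 | step 14 | (3R,3aS,4R,8aR)-3-isopropyl-6,8a-dimethyl-1,2,3,3a,4,5,8,8a-octahydroazulene-3,4-diol | CC1=CC[C@@]2(C)CC[C@@](O)(C(C)C)[C@@H]2[C@H](O)C1
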